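Remark on the chemistry: the SMILES is taken as the definition of the structure. Ring A is numbered with C1 at the ethylene bridge, C2 and C6 at the two 4-hydroxybenzyl groups, C3 at the free hydroxyl, C4 at the only ring hydrogen and C5 at the methoxy group. Ring B is the 3-methoxyphenyl ring, and rings C and D are the two 4-hydroxyphenyl rings.

## Analysis of the target

The target is an open assembly of four benzene rings without any stereocentre: ring A and ring B are joined by a CH2–CH2 bridge, and rings C and D hang on C2 and C6 of ring A through one CH2 group each. Ring A is pentasubstituted (bridge at C1, benzyl groups at C2 and C6, hydroxyl at C3, methoxy at C5, hydrogen at C4). The problem is therefore purely constitutional: three neighbouring carbon substituents (C6, C1, C2) must be placed on a crowded ring between two meta oxygens. The sensitive groups are the three free phenols, the electron-rich ring A (oxidation in base, electrophilic attack at C4) and the 4-hydroxybenzyl units, which can ionise to quinone methides under oxidising or strongly acidic conditions. The doubly benzylic CH2 groups are also acidic towards organolithium reagents. The two hard points are the regiocontrolled construction of ring A and the distinction between O3 (free) and O5 (methylated) while two further phenols and a further methyl ether are present. The strategy rests on the hidden symmetry of ring A: apart from the O-methyl group it has a mirror plane through C1 and C4. C2 to C6, with the oxygens on C3 and C5 and the two benzyl groups, therefore map onto a symmetric 1,7-diarylheptane-3,5-dione, and C1 with the bridge and ring B maps onto the carbonyl carbon of a cinnamoyl unit.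

## Retrosynthetic reasoning

Target 12 to 11. No skeletal bond is cut. The saturated bridge is traced back to an E alkene and the phenols of rings C and D to benzyl ethers, so that one catalytic hydrogenation ends the synthesis. Benzyl is chosen because it survives strong amide base, aqueous hydroxide and O-methylation, and because it keeps rings C and D masked while ring A is methylated.

11 to 10. The O5–CH3 bond is cut. In 10 the two ring A hydroxyls are mirror images of each other, so methylation of either gives the same ether 11 and no regiochemical question arises. The price is that mono- versus bis-methylation is controlled only by stoichiometry.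

10 to 4 and 7 (through 9 and 8). Ring A is opened at C1–C6 (aldol, through cyclic aldol 9) and then at C1–C2 (acylation, through triketone 8). Both bonds meet at C1, the only ring carbon that carries neither oxygen nor a benzyl group, so everything else in ring A is already present in the symmetric diketone 4. Cutting the C2–CH2 and C6–CH2 bonds instead would call for two benzylations of a resorcinol ortho to oxygen with C4 left untouched. Cutting the bridge at C1 would call for a coupling at a position flanked by two benzyl groups. The forward reaction has to acylate the dianion of 4 at a terminal carbon, attack the carbonyl rather than the double bond of 7, and then fold in one sense only. The styryl group of 7 secures the last point, because that side of C1 has no enolisable hydrogen.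

7 to 5. The amide C–N bond is cut. The N-methoxy-N-methyl amide is wanted because its tetrahedral adduct is stable until work-up, so that the acidic triketone does not appear while dianion is still present.

4 to 3 and 2, then 3 to 1 and 2. The two CH2–CH2 bonds that link the benzylic carbons to the diketone chain are cut in turn. Each is formed by alkylation of a β-diketone dianion at its terminal carbon with benzylic chloride 2. The symmetry of 4 lets the same electrophile serve twice, and the five-carbon core comes from 1.

## Alternatives that were turned down

Alternative 1: The bridge is disconnected at both aryl–CH2 bonds (C1–Cα on ring A and Cβ–C1′ on ring B). This gives the ring A bromide A2, the vinylboronic pinacol ester A3 and the aryl triflate A4. In the forward step, halogen–lithium exchange on A2 and addition to A3 give a boron ate complex. A palladium catalyst with a ferrocenyl bisphosphine inserts into A4, the cationic divalent palladium aryl activates the vinyl group, ring A migrates from boron to Cα, and reductive elimination joins Cβ to ring B. The product is the secondary boronate A1.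
- For it: both bridge bonds form in one convergent operation, and O3 and O5 are differentiated from the start (benzyl against methyl). On that point it is stronger than the chosen route, which has to methylate statistically.
- Against it: the step does not build ring A. A2 already holds all five substituents, and placing bromine, two benzyl groups and two different ethers around one ring would take longer than the whole chosen route.
- The aryllithium sits between two diarylmethane CH2 groups whose protons are far more acidic than an arene C–H, so proton transfer competes with ate formation.
- A 2,6-disubstituted aryl group must migrate in a crowded ate complex.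
- The boron atom and the stereocentre at Cα of A1 are unwanted and cost a protodeboronation step.
- Comparison: the chosen strategy builds ring A with all its substituents and the bridge carbons in one flask from symmetric precursors, in six steps overall.

Alternative 2: Ring A is disconnected at C1–C6 and C4–C5 into the benzylmalonate A6 and the enone A7. In the forward step, methoxide forms the anion of A6, which adds to the β-carbon of A7 (C1–C6). The enolate then equilibrates to the methyl ketone enolate, which attacks a malonate ester (C4–C5) in a Claisen-type closure to the cyclohexane-1,3-dione A5.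
- For it: the reagents are cheap and the chemistry is classical. After loss of the ester the dione forms only a mono enol ether, so aromatisation of that ether would give the O5-methyl, O3-hydroxyl pattern cleanly. On that point it is stronger than the chosen route.
- Against it: the Michael step must join a fully substituted malonate carbanion to the β-carbon of an α-branched, β-alkylated enone. This makes a quaternary carbon next to a tertiary one, the least favourable kind of conjugate addition, and it is reversible.
- A7 has γ-hydrogens, so dienolate formation competes.
- A5 is at the wrong oxidation level. It needs removal of a hindered quaternary ester and dehydrogenation to the arene in the presence of benzyl ethers and benzylic CH2 groups.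
- A7 itself needs a regiocontrolled crossed aldol condensation, and the count rises to eight steps or more.
- Comparison: the chosen strategy reaches the aromatic oxidation level by simple dehydration, creates no quaternary centre and needs no redox adjustment.

Alternative 3: Ring A is disconnected at C6–C1 and C3–C2 into the 1-silyloxy-1,3-dimethoxy diene A9 and the ynone A10. In the forward step a Diels–Alder reaction joins the benzyl-bearing diene terminus to the β-carbon of A10 and the ketene acetal carbon to its α-carbon. The cyclohexadiene loses methanol and the silyl group on acidic work-up to give the phenol A8, hydrogen-bonded to its aroyl group.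
- For it: regiochemistry follows from the polarisation of both partners, the bridge is already saturated, and O3 is free while O5 is methylated directly. On that last point it is stronger than the chosen route.
- Against it: both reacting termini are substituted (a CH2-aryl group on the diene, an alkyl chain on the ynone β-carbon). This slows the cycloaddition of a diene that is labile to hydrolysis and to silyl migration.
- A8 carries C2's side-chain carbon at the ketone level, so a chelated ortho-hydroxy diaryl ketone must still be reduced to CH2.
- A9 and A10 each need about three steps, so the total is about nine steps.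
- Comparison: the chosen strategy brings in both benzyl groups at the correct oxidation level and is shorter, but it gives up the built-in oxygen differentiation.

Key step: step 4

## Steps

Step 1
Reactants: 1 acetylacetone (pentane-2,4-dione); 2 4-benzyloxybenzyl chloride
Product: 3 6-(4-benzyloxyphenyl)hexane-2,4-dione
Conditions: LiN(iPr)2 (2.1 equiv), THF, 0 °C; 2 (0.9 equiv), −78 → 0 °C; aq NH4Cl
Reagents that add atoms: none
Why: Alkylation of a β-diketone dianion; the second-formed terminal carbanion is far more nucleophilic than the stabilised central carbon and displaces the benzylic chloride by SN2, and a small excess of dianion limits double alkylation.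

Step 2
Reactants: 3 6-(4-benzyloxyphenyl)hexane-2,4-dione; 2 4-benzyloxybenzyl chloride
Product: 4 1,7-bis(4-benzyloxyphenyl)heptane-3,5-dione
Conditions: LiN(iPr)2 (2.1 equiv), THF, −78 → 0 °C; 2 (1.0 equiv), −78 → 0 °C; aq NH4Cl
Reagents that add atoms: none
Why: Second dianion alkylation; kinetic deprotonation of the mono-enolate should occur at the methyl group rather than at the more substituted methylene, so the second benzyl group enters at the other chain end and gives the symmetric diketone.

Step 3
Reactants: 5 (E)-3-methoxycinnamic acid
Product: 7 (E)-N-methoxy-N-methyl-3-(3-methoxyphenyl)prop-2-enamide, via acyl imidazole 6 (not isolated)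
Conditions: CDI (1.1 equiv), CH2Cl2, rt; then MeNH(OMe)·HCl (1.2 equiv), rt
Reagents that add atoms: N,O-dimethylhydroxylamine hydrochloride, CNOC.Cl
Why: Amide formation through an acyl imidazole; carbonyldiimidazole activates the acid with loss of CO2 and the amine salt displaces imidazole, leaving the E alkene untouched.

Step 4
Reactants: 4 1,7-bis(4-benzyloxyphenyl)heptane-3,5-dione; 7 (E)-N-methoxy-N-methyl-3-(3-methoxyphenyl)prop-2-enamide
Product: 10 (E)-2,6-bis(4-benzyloxybenzyl)-3,5-dihydroxy-3'-methoxystilbene, via triketone 8 (not isolated), via cyclic aldol 9 (not isolated)
Conditions: LiN(iPr)2 (2.2 equiv), THF, −78 → 0 °C; 7 (1.0 equiv), −78 → 0 °C; then 2 M aq KOH, MeOH, rt → 40 °C, argon; aq HCl to pH 3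
Reagents that add atoms: none
Why: Lithium diisopropylamide (two equivalents) converts 4 into its dianion, and the less stabilised carbanion at C2 adds to the carbonyl of Weinreb amide 7 to give a chelated N-methoxy-N-methyl hemiaminal alkoxide that does not collapse in the flask, so no acidic triketone appears to quench unreacted dianion and no second addition can occur; this Claisen-type acylation forms C1–C2. Aqueous KOH then releases triketone 8, whose enolate across C5–C6 adds to the C1 ketone (C1–C6) in a 6-(enolendo)-exo-trig aldol closure to cyclic aldol 9, and loss of water followed by enolisation of the two remaining carbonyls gives resorcinol 10. The closest known reaction type is the acylation of β-diketone dianions to 1,3,5-triketones and their hydroxide-mediated aldol aromatisation to 5-substituted resorcinols, the same fold that stilbene synthases use. No stereocentre survives, because those of 8 and 9 are erased on aromatisation and the E alkene is carried over from 7. Three selectivities are needed. Terminal rather than central acylation follows from the higher nucleophilicity of the second-formed carbanion. Carbonyl rather than conjugate attack on 7 is favoured because a hard lithium carbanion meets a β-carbon that the amide group deactivates. Only one aldol fold is open because C1 carries a styryl group without enolisable hydrogen, and additions of carbon or oxygen to the styryl β-carbon are expected to be reversible under hydroxide whereas the aromatisation is not.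

Step 5
Reactants: 10 (E)-2,6-bis(4-benzyloxybenzyl)-3,5-dihydroxy-3'-methoxystilbene
Product: 11 (E)-2,6-bis(4-benzyloxybenzyl)-3-hydroxy-5,3'-dimethoxystilbene
Conditions: MeI (1.0 equiv), K2CO3 (1.0 equiv), acetone, rt; recovered 10 resubmitted
Reagents that add atoms: iodomethane, CI
Why: Williamson ether synthesis on a symmetric resorcinol; the two hydroxyls are equivalent, so only one mono-ether can form, and rings C and D stay masked as benzyl ethers, so that limiting the methylating agent is the only control needed.

Step 6
Reactants: 11 (E)-2,6-bis(4-benzyloxybenzyl)-3-hydroxy-5,3'-dimethoxystilbene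
Product: 12 2,6-bis(4-hydroxybenzyl)-3-hydroxy-5,3'-dimethoxybibenzyl (target)
Conditions: H2 (1 atm), Pd/C (10%), EtOAc–MeOH, rt
Reagents that add atoms: none
Why: Heterogeneous catalytic hydrogenation; the stilbene double bond is saturated and both aryl benzyl ethers are cleaved by hydrogenolysis, while aryl methyl ethers, phenols and the diarylmethane C–C bonds are inert under these conditions.

## Compound list

1 | acetylacetone (pentane-2,4-dione) | CC(=O)CC(C)=O | starting material
2 | 4-benzyloxybenzyl chloride | ClCc1ccc(OCc2ccccc2)cc1 | starting material
3 | 6-(4-benzyloxyphenyl)hexane-2,4-dione | CC(=O)CC(=O)CCc1ccc(OCc2ccccc2)cc1 | intermediate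
4 | 1,7-bis(4-benzyloxyphenyl)heptane-3,5-dione | O=C(CCc1ccc(OCc2ccccc2)cc1)CC(=O)CCc1ccc(OCc2ccccc2)cc1 | intermediate
5 | (E)-3-methoxycinnamic acid | COc1cccc(/C=C/C(=O)O)c1 | starting material
6 | (E)-1-(imidazol-1-yl)-3-(3-methoxyphenyl)prop-2-en-1-one (acyl imidazole) | COc1cccc(/C=C/C(=O)n2ccnc2)c1 | intermediate
7 | (E)-N-methoxy-N-methyl-3-(3-methoxyphenyl)prop-2-enamide | COc1cccc(/C=C/C(=O)N(C)OC)c1 | intermediate
8 | (E)-4-(4-benzyloxybenzyl)-9-(4-benzyloxyphenyl)-1-(3-methoxyphenyl)non-1-ene-3,5,7-trione (racemic at C4, enolisable) | COc1cccc(/C=C/C(=O)C(Cc2ccc(OCc3ccccc3)cc2)C(=O)CC(=O)CCc2ccc(OCc3ccccc3)cc2)c1 | intermediate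
9 | 4,6-bis(4-benzyloxybenzyl)-5-hydroxy-5-[(E)-2-(3-methoxyphenyl)ethenyl]cyclohexane-1,3-dione (diastereomer mixture) | COc1cccc(/C=C/C2(O)C(Cc3ccc(OCc4ccccc4)cc3)C(=O)CC(=O)C2Cc2ccc(OCc3ccccc3)cc2)c1 | intermediate
10 | (E)-2,6-bis(4-benzyloxybenzyl)-3,5-dihydroxy-3'-methoxystilbene | COc1cccc(/C=C/c2c(Cc3ccc(OCc4ccccc4)cc3)c(O)cc(O)c2Cc2ccc(OCc3ccccc3)cc2)c1 | intermediate
11 | (E)-2,6-bis(4-benzyloxybenzyl)-3-hydroxy-5,3'-dimethoxystilbene | COc1cccc(/C=C/c2c(Cc3ccc(OCc4ccccc4)cc3)c(O)cc(OC)c2Cc2ccc(OCc3ccccc3)cc2)c1 | intermediate
12 | 2,6-bis(4-hydroxybenzyl)-3-hydroxy-5,3'-dimethoxybibenzyl | COc1cccc(CCc2c(Cc3ccc(O)cc3)c(O)cc(OC)c2Cc2ccc(O)cc2)c1 | target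

## Step count and least certain steps

Total: 6 steps. Longest linear sequence: 5 steps (steps 1, 2, 4, 5 and 6); step 3 is a one-step side branch.

Step 4 (key step). The most likely failure is in the acylation half. The attacking carbanion is secondary and flanked by a benzyl group, so addition to the amide carbonyl may be outrun by conjugate addition to the cinnamoyl double bond or by proton transfer. In the hydroxide half, closure of the central carbanion or of an enol oxygen onto the styryl β-carbon, or retro-Claisen cleavage, may compete with the slower aldol fold onto a hindered, conjugated ketone. Fallback, setting out from 4: the carbonyl partner is taken at the aldehyde level. The dianion of 4 is treated at −78 °C with (E)-3-(3-methoxyphenyl)prop-2-enal F1, which hard lithium carbanions attack at the carbonyl carbon much faster than they attack an amide. This should give the allylic alcohol (E)-4-(4-benzyloxybenzyl)-9-(4-benzyloxyphenyl)-3-hydroxy-1-(3-methoxyphenyl)non-1-ene-5,7-dione F2. Oxidation of the allylic alcohol with MnO2 in CH2Cl2 returns to the route at triketone 8, now isolated. Its cyclisation to 10 can then be studied on its own in aqueous KOH or buffered base.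

Step 5. Over-methylation is the likely failure, since the second hydroxyl is about as reactive as the first, so the conversion is statistical. C-methylation at the activated C4 position is a minor risk. Fallback, setting out from 10: the selectivity problem is turned into a deprotection, which is electronically biased. Ac2O and pyridine give the diacetate (E)-2,6-bis(4-benzyloxybenzyl)-3,5-diacetoxy-3'-methoxystilbene F3. One equivalent of NaOMe in THF–MeOH at −20 °C removes one acetate, because the phenoxide so formed makes the remaining ester a poorer acyl donor, giving the monoacetate (E)-3-acetoxy-2,6-bis(4-benzyloxybenzyl)-5-hydroxy-3'-methoxystilbene F4. A Mitsunobu methylation (MeOH, PPh3, DIAD, THF), neutral so that acetyl transfer between phenols is avoided, gives (E)-3-acetoxy-2,6-bis(4-benzyloxybenzyl)-5,3'-dimethoxystilbene F5. Methanolysis with K2CO3 in MeOH returns to the route at 11.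

Step 2 (the same concern applies to step 1). Proton exchange between the product mono-enolate and unreacted dianion may lead to a second alkylation on the same carbon, and deprotonation on the already substituted side may give the branched isomer. Fallback, setting out from 1 and replacing steps 1 and 2: a boron-templated double aldol condensation of 1 with 4-benzyloxybenzaldehyde F6 (B2O3, B(OBu)3, n-BuNH2, EtOAc, 80 °C; then dilute HCl) gives (1E,6E)-1,7-bis(4-benzyloxyphenyl)hepta-1,6-diene-3,5-dione F7. Homogeneous hydrogenation of the two enone double bonds with H2 and RhCl(PPh3)3 in THF–EtOH, which does not cleave benzyl ethers, returns to the route at 4.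

## Further compounds

F1 | step 4 | (E)-3-(3-methoxyphenyl)prop-2-enal (purchased partner of the fallback) | COc1cccc(/C=C/C=O)c1
F2 | step 4 | (E)-4-(4-benzyloxybenzyl)-9-(4-benzyloxyphenyl)-3-hydroxy-1-(3-methoxyphenyl)non-1-ene-5,7-dione (diastereomer mixture) | COc1cccc(/C=C/C(O)C(Cc2ccc(OCc3ccccc3)cc2)C(=O)CC(=O)CCc2ccc(OCc3ccccc3)cc2)c1
F3 | step 5 | (E)-2,6-bis(4-benzyloxybenzyl)-3,5-diacetoxy-3'-methoxystilbene | COc1cccc(/C=C/c2c(Cc3ccc(OCc4ccccc4)cc3)c(OC(C)=O)cc(OC(C)=O)c2Cc2ccc(OCc3ccccc3)cc2)c1
F4 | step 5 | (E)-3-acetoxy-2,6-bis(4-benzyloxybenzyl)-5-hydroxy-3'-methoxystilbene | COc1cccc(/C=C/c2c(Cc3ccc(OCc4ccccc4)cc3)c(O)cc(OC(C)=O)c2Cc2ccc(OCc3ccccc3)cc2)c1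
F5 | step 5 | (E)-3-acetoxy-2,6-bis(4-benzyloxybenzyl)-5,3'-dimethoxystilbene | COc1cccc(/C=C/c2c(Cc3ccc(OCc4ccccc4)cc3)c(OC)cc(OC(C)=O)c2Cc2ccc(OCc3ccccc3)cc2)c1
F6 | step 2 | 4-benzyloxybenzaldehyde (purchased partner of the fallback) | O=Cc1ccc(OCc2ccccc2)cc1
F7 | step 2 | (1E,6E)-1,7-bis(4-benzyloxyphenyl)hepta-1,6-diene-3,5-dione | O=C(/C=C/c1ccc(OCc2ccccc2)cc1)CC(=O)/C=C/c1ccc(OCc2ccccc2)cc1
A1 | alternative 1 | 2-[1-[3-benzyloxy-2,6-bis(4-benzyloxybenzyl)-5-methoxyphenyl]-2-(3-methoxyphenyl)ethyl]-4,4,5,5-tetramethyl-1,3,2-dioxaborolane (racemic) | COc1cccc(CC(B2OC(C)(C)C(C)(C)O2)c2c(Cc3ccc(OCc4ccccc4)cc3)c(OCc3ccccc3)cc(OC)c2Cc2ccc(OCc3ccccc3)cc2)c1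
A2 | alternative 1 | 1-benzyloxy-2,4-bis(4-benzyloxybenzyl)-3-bromo-5-methoxybenzene | COc1cc(OCc2ccccc2)c(Cc2ccc(OCc3ccccc3)cc2)c(Br)c1Cc1ccc(OCc2ccccc2)cc1
A3 | alternative 1 | 4,4,5,5-tetramethyl-2-vinyl-1,3,2-dioxaborolane | C=CB1OC(C)(C)C(C)(C)O1
A4 | alternative 1 | 3-methoxyphenyl trifluoromethanesulfonate | COc1cccc(OS(=O)(=O)C(F)(F)F)c1
A5 | alternative 2 | methyl 1,3-bis(4-benzyloxybenzyl)-2-[2-(3-methoxyphenyl)ethyl]-4,6-dioxocyclohexane-1-carboxylate (diastereomer mixture) | COC(=O)C1(Cc2ccc(OCc3ccccc3)cc2)C(CCc2cccc(OC)c2)C(Cc2ccc(OCc3ccccc3)cc2)C(=O)CC1=O
A6 | alternative 2 | dimethyl 2-(4-benzyloxybenzyl)malonate | COC(=O)C(Cc1ccc(OCc2ccccc2)cc1)C(=O)OC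
A7 | alternative 2 | (E)-3-(4-benzyloxybenzyl)-6-(3-methoxyphenyl)hex-3-en-2-one | CC(=O)/C(Cc1ccc(OCc2ccccc2)cc1)=C/CCc1cccc(OC)c1
A8 | alternative 3 | 2-(4-benzyloxybenzoyl)-6-(4-benzyloxybenzyl)-3-hydroxy-5,3'-dimethoxybibenzyl | COc1cccc(CCc2c(C(=O)c3ccc(OCc4ccccc4)cc3)c(O)cc(OC)c2Cc2ccc(OCc3ccccc3)cc2)c1
A9 | alternative 3 | 5-(4-benzyloxyphenyl)-1,3-dimethoxy-1-(trimethylsilyloxy)penta-1,3-diene (geometry of both double bonds left open) | COC(=CC(OC)=CCc1ccc(OCc2ccccc2)cc1)O[Si](C)(C)C
A10 | alternative 3 | 1-(4-benzyloxyphenyl)-5-(3-methoxyphenyl)pent-2-yn-1-one | COc1cccc(CCC#CC(=O)c2ccc(OCc3ccccc3)cc2)c1
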